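The chain is numbered C1 (benzylic CH2 on the 3,4-dihydroxy-5-methoxyphenyl ring, ring A) to C7 (benzylic CH2 on the guaiacyl ring, ring B). The route rests on reading the C3 ketone and the C5 carbinol as the C=N and O–C ends of a 2-isoxazoline ring. One tartrate-directed nitrile oxide cycloaddition to allyl alcohol forms C3–C4 and O–C5, closes that ring and sets C5, so the aldol unit is stored in a form that cannot dehydrate. The precursor is a benzyl-protected 3-arylpropanohydroximoyl chloride carrying ring A and C1–C3. Ring B and C7 are added later at C6, then N–O cleavage and debenzylation release the target.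

Key step: step 6

Remark: the aldoxime is expected as an E/Z mixture (drawn E), both isomers converging on the same hydroximoyl chloride; the (S,S)-tartrate is assigned to the 5S series by analogy with simpler nitrile oxides, to be confirmed on the cycloadduct by MTPA ester analysis.

Step 1
Reactants: 1 3,4-dihydroxy-5-methoxybenzaldehyde (5-hydroxyvanillin)
Product: 2 3,4-bis(benzyloxy)-5-methoxybenzaldehyde
Conditions: BnBr (2.4 equiv), K2CO3 (3 equiv), DMF, 60 °C
Reagents that add atoms: benzyl bromide, BrCc1ccccc1
Why: Williamson ether synthesis, in which both phenoxides formed by K2CO3 are alkylated by the benzylic bromide while the aldehyde is untouched.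

Step 2
Reactants: 2 3,4-bis(benzyloxy)-5-methoxybenzaldehyde
Product: 3 (E)-3-[3,4-bis(benzyloxy)-5-methoxyphenyl]prop-2-enal
Conditions: Ph3P=CHCHO (1.2 equiv), toluene, 90 °C
Reagents that add atoms: (triphenylphosphoranylidene)acetaldehyde, O=CC=P(c1ccccc1)(c1ccccc1)c1ccccc1
Why: Wittig olefination with the stabilised formyl ylide is E-selective and adds C2 and C3 in one operation, the small excess of ylide limiting a second homologation of the less reactive enal.

Step 3
Reactants: 3 (E)-3-[3,4-bis(benzyloxy)-5-methoxyphenyl]prop-2-enal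
Product: 4 3-[3,4-bis(benzyloxy)-5-methoxyphenyl]propanal
Conditions: Hantzsch ester (diethyl 2,6-dimethyl-1,4-dihydropyridine-3,5-dicarboxylate, 1.1 equiv), dibenzylammonium trifluoroacetate (10 mol%), THF, rt
Reagents that add atoms: none
Why: Organocatalytic transfer hydrogenation under iminium activation, in which the dihydropyridine delivers hydride to the β-carbon so that only the C=C bond is reduced and the aldehyde and benzyl ethers survive.

Step 4
Reactants: 4 3-[3,4-bis(benzyloxy)-5-methoxyphenyl]propanal
Product: 5 3-[3,4-bis(benzyloxy)-5-methoxyphenyl]propanal oxime (E/Z mixture, drawn E)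
Conditions: NH2OH·HCl (1.3 equiv), NaOAc (1.5 equiv), EtOH/H2O, rt
Reagents that add atoms: hydroxylamine hydrochloride, NO.Cl
Why: Oxime condensation of the aldehyde with hydroxylamine under acetate buffering, the E/Z composition being irrelevant because both isomers are chlorinated to the same product.

Step 5
Reactants: 5 3-[3,4-bis(benzyloxy)-5-methoxyphenyl]propanal oxime
Product: 6 (Z)-3-[3,4-bis(benzyloxy)-5-methoxyphenyl]-N-hydroxypropanimidoyl chloride
Conditions: NCS (1.05 equiv), DMF, 0 °C to rt; extractive work-up, used without purification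
Reagents that add atoms: N-chlorosuccinimide, O=C1CCC(=O)N1Cl
Why: Electrophilic chlorination of the aldoxime carbon with NCS in DMF is the standard entry to hydroximoyl chlorides, and with one equivalent at 0 °C the oxime should react faster than the trialkoxyarene ring.

Step 6
Reactants: 6 (Z)-3-[3,4-bis(benzyloxy)-5-methoxyphenyl]-N-hydroxypropanimidoyl chloride; 7 allyl alcohol (prop-2-en-1-ol)
Product: 10 (S)-{3-[2-(3,4-bis(benzyloxy)-5-methoxyphenyl)ethyl]-4,5-dihydroisoxazol-5-yl}methanol, via zinc allyloxide tartrate complex 8 (not isolated), via nitrile oxide 9 (not isolated)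
Conditions: 7 (1.2 equiv), Et2Zn (1.2 equiv), then (S,S)-diisopropyl tartrate (1.2 equiv), then Et2Zn (1.2 equiv), then 6 (slow addition), CHCl3, 1,4-dioxane (additive), 0 °C; aq NH4Cl
Reagents that add atoms: none
Why: Et2Zn turns allyl alcohol into a zinc alkoxide that the (S,S)-tartrate bridges to a second, ethyl-bearing zinc centre (8); that centre deprotonates the N–OH group of 6, chloride passes to zinc, and nitrile oxide 9 is released next to the bound alkene. The closest known reaction type is the tartrate–zinc mediated enantioselective Huisgen 1,3-dipolar cycloaddition of nitrile oxides to allylic alcohols. The isoxazoline ring closes by a concerted suprafacial [3+2] cycloaddition in which C3–C4 and O–C5 form together, not by a stepwise cyclisation. The new stereocentre C5 is set under reagent control by the chiral tartrate dizinc template, which exposes one enantiotopic face of the alkene; the (S,S)-ester is chosen because the (R,R)-ester is expected to give the 5R series. The step needs regioselectivity (oxygen on the substituted alkene carbon C5), which the intrinsic preference of monosubstituted alkenes and the zinc tether secure, and it needs cycloaddition to outrun furoxan dimerisation, which slow addition of 6 to an excess of the alkoxide complex secures. The benzyl ethers and the electron-rich ring A are inert to Et2Zn at 0 °C.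

Step 7
Reactants: 11 4-(benzyloxy)-3-methoxybenzyl alcohol
Product: 12 4-(benzyloxy)-3-methoxybenzyl chloride
Conditions: SOCl2 (1.2 equiv), CH2Cl2, 0 °C to rt
Reagents that add atoms: thionyl chloride, ClS(Cl)=O
Why: Chlorodehydroxylation of an electron-rich benzylic alcohol with SOCl2 is fast at low temperature, and the aryl benzyl ether tolerates the HCl released.

Step 8
Reactants: 10 (S)-{3-[2-(3,4-bis(benzyloxy)-5-methoxyphenyl)ethyl]-4,5-dihydroisoxazol-5-yl}methanol
Product: 13 (S)-{3-[2-(3,4-bis(benzyloxy)-5-methoxyphenyl)ethyl]-4,5-dihydroisoxazol-5-yl}methyl trifluoromethanesulfonate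
Conditions: Tf2O (1.2 equiv), 2,6-lutidine (1.5 equiv), CH2Cl2, −78 °C; cold aqueous work-up, used at once
Reagents that add atoms: trifluoromethanesulfonic anhydride, O=S(=O)(OS(=O)(=O)C(F)(F)F)C(F)(F)F
Why: O-Sulfonylation of the primary alcohol with Tf2O and a hindered base activates C6 without breaking any bond at C5, so the configuration is retained.

Step 9
Reactants: 13 (S)-{3-[2-(3,4-bis(benzyloxy)-5-methoxyphenyl)ethyl]-4,5-dihydroisoxazol-5-yl}methyl trifluoromethanesulfonate; 12 4-(benzyloxy)-3-methoxybenzyl chloride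
Product: 15 (R)-3-[2-(3,4-bis(benzyloxy)-5-methoxyphenyl)ethyl]-5-{2-[4-(benzyloxy)-3-methoxyphenyl]ethyl}-4,5-dihydroisoxazole, via [4-(benzyloxy)-3-methoxybenzyl]magnesium chloride 14 (not isolated)
Conditions: 12, Mg turnings, 2-MeTHF, 0 °C to rt (slow addition, dilute); then 13, CuBr·SMe2 (10 mol%), THF, −78 to −20 °C
Reagents that add atoms: none
Why: Copper-catalysed sp3–sp3 cross-coupling of a primary alkyl triflate with a benzylic magnesium reagent forms C6–C7 by SN2 displacement well below the temperature at which the nucleophile would add to C=N or deprotonate C4, and C5 is not involved (its descriptor changes to R only through the priority rules).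

Step 10
Reactants: 15 (R)-3-[2-(3,4-bis(benzyloxy)-5-methoxyphenyl)ethyl]-5-{2-[4-(benzyloxy)-3-methoxyphenyl]ethyl}-4,5-dihydroisoxazole
Product: 17 (R)-1-[3,4-bis(benzyloxy)-5-methoxyphenyl]-7-[4-(benzyloxy)-3-methoxyphenyl]-5-hydroxyheptan-3-one, via β-hydroxy imine 16 (not isolated)
Conditions: H2 (1 atm), Raney Ni, B(OH)3 (3 equiv), MeOH/H2O (5:1), rt
Reagents that add atoms: water, O
Why: Reductive hydrolytic isoxazoline cleavage, in which hydrogenolysis of the weak N–O bond gives the β-hydroxy imine and the boric acid-buffered aqueous methanol hydrolyses it to the ketone before further reduction, leaving the C5–O bond intact and avoiding dehydration or retro-aldol cleavage.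

Step 11
Reactants: 17 (R)-1-[3,4-bis(benzyloxy)-5-methoxyphenyl]-7-[4-(benzyloxy)-3-methoxyphenyl]-5-hydroxyheptan-3-one
Product: 18 (R)-1-(3,4-dihydroxy-5-methoxyphenyl)-5-hydroxy-7-(4-hydroxy-3-methoxyphenyl)heptan-3-one
Conditions: H2 (1 atm), 10% Pd/C, EtOAc/MeOH, rt; degassed solvents, filtration under argon
Reagents that add atoms: none
Why: Palladium-catalysed hydrogenolysis cleaves the three aryl benzyl ethers, while the aliphatic ketone and the non-benzylic secondary alcohol are inert at atmospheric pressure.

Compound list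
1 | 3,4-dihydroxy-5-methoxybenzaldehyde (5-hydroxyvanillin) | COc1cc(C=O)cc(O)c1O | starting material
2 | 3,4-bis(benzyloxy)-5-methoxybenzaldehyde | COc1cc(C=O)cc(OCc2ccccc2)c1OCc1ccccc1 | intermediate
3 | (E)-3-[3,4-bis(benzyloxy)-5-methoxyphenyl]prop-2-enal | COc1cc(/C=C/C=O)cc(OCc2ccccc2)c1OCc1ccccc1 | intermediate
4 | 3-[3,4-bis(benzyloxy)-5-methoxyphenyl]propanal | COc1cc(CCC=O)cc(OCc2ccccc2)c1OCc1ccccc1 | intermediate
5 | 3-[3,4-bis(benzyloxy)-5-methoxyphenyl]propanal oxime (E/Z mixture, drawn E) | COc1cc(CC/C=N/O)cc(OCc2ccccc2)c1OCc1ccccc1 | intermediate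
6 | (Z)-3-[3,4-bis(benzyloxy)-5-methoxyphenyl]-N-hydroxypropanimidoyl chloride | Cl/C(CCc1cc(OC)c(OCc2ccccc2)c(OCc2ccccc2)c1)=N\O | intermediate
7 | allyl alcohol (prop-2-en-1-ol) | C=CCO | starting material
8 | allyloxyzinc ethylzinc (S,S)-diisopropyl tartrate complex (monomeric drawing of an aggregate, formed in the flask, not isolated) | C=CCO[Zn]O[C@H](C(=O)OC(C)C)[C@H](O[Zn]CC)C(=O)OC(C)C | intermediate
9 | 3-[3,4-bis(benzyloxy)-5-methoxyphenyl]propanenitrile oxide (formed in the flask, not isolated) | COc1cc(CCC#[N+][O-])cc(OCc2ccccc2)c1OCc1ccccc1 | intermediate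
10 | (S)-{3-[2-(3,4-bis(benzyloxy)-5-methoxyphenyl)ethyl]-4,5-dihydroisoxazol-5-yl}methanol | OC[C@@H]1CC(CCc2cc(OC)c(OCc3ccccc3)c(OCc3ccccc3)c2)=NO1 | intermediate
11 | 4-(benzyloxy)-3-methoxybenzyl alcohol | COc1cc(CO)ccc1OCc1ccccc1 | starting material
12 | 4-(benzyloxy)-3-methoxybenzyl chloride | COc1cc(CCl)ccc1OCc1ccccc1 | intermediate
13 | (S)-{3-[2-(3,4-bis(benzyloxy)-5-methoxyphenyl)ethyl]-4,5-dihydroisoxazol-5-yl}methyl trifluoromethanesulfonate | O=S(=O)(OC[C@@H]1CC(CCc2cc(OC)c(OCc3ccccc3)c(OCc3ccccc3)c2)=NO1)C(F)(F)F | intermediate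
14 | [4-(benzyloxy)-3-methoxybenzyl]magnesium chloride (formed in the flask, not isolated) | COc1cc(C[Mg]Cl)ccc1OCc1ccccc1 | intermediate
15 | (R)-3-[2-(3,4-bis(benzyloxy)-5-methoxyphenyl)ethyl]-5-{2-[4-(benzyloxy)-3-methoxyphenyl]ethyl}-4,5-dihydroisoxazole | COc1cc(CC[C@@H]2CC(CCc3cc(OC)c(OCc4ccccc4)c(OCc4ccccc4)c3)=NO2)ccc1OCc1ccccc1 | intermediate
16 | (R)-1-[3,4-bis(benzyloxy)-5-methoxyphenyl]-7-[4-(benzyloxy)-3-methoxyphenyl]-3-iminoheptan-5-ol (formed in the flask, not isolated) | COc1cc(CC[C@@H](O)CC(=N)CCc2cc(OC)c(OCc3ccccc3)c(OCc3ccccc3)c2)ccc1OCc1ccccc1 | intermediate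
17 | (R)-1-[3,4-bis(benzyloxy)-5-methoxyphenyl]-7-[4-(benzyloxy)-3-methoxyphenyl]-5-hydroxyheptan-3-one | COc1cc(CC[C@@H](O)CC(=O)CCc2cc(OC)c(OCc3ccccc3)c(OCc3ccccc3)c2)ccc1OCc1ccccc1 | intermediate
18 | (R)-1-(3,4-dihydroxy-5-methoxyphenyl)-5-hydroxy-7-(4-hydroxy-3-methoxyphenyl)heptan-3-one | COc1cc(CC[C@@H](O)CC(=O)CCc2cc(O)c(O)c(OC)c2)ccc1O | target

Total step count: 11 steps.
Longest linear sequence: 10 steps (steps 1 to 6 and 8 to 11, from 1); step 7 is a one-step side branch.

Steps most likely to fail

Step 6. The flexible aliphatic nitrile oxide may be discriminated poorly between the two alkene faces, or dimerisation of the dipole may outrun the cycloaddition. Fallback, setting out from 6 and 7 and coming back at 10: stereocontrol is replaced by resolution. Slow addition of 6 to allyl alcohol 7 and Et3N in Et2O at 0 °C (uncatalysed Huisgen cycloaddition, same regiochemistry) should give racemic {3-[2-(3,4-bis(benzyloxy)-5-methoxyphenyl)ethyl]-4,5-dihydroisoxazol-5-yl}methanol F1. Preparative chromatography on a chiral stationary phase (cellulose tris(3,5-dimethylphenylcarbamate)) should then separate 10 from the unwanted (R)-{3-[2-(3,4-bis(benzyloxy)-5-methoxyphenyl)ethyl]-4,5-dihydroisoxazol-5-yl}methanol F2. The enantiomers would be assigned by comparison with partially enriched material from step 6.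

Step 9. Homocoupling may consume the benzylic chloride while the magnesium reagent forms, the triflate may decompose before it couples, or the basic nucleophile may deprotonate C4 or add to C=N. Fallback, setting out from 10 and 12 and coming back at 15: a stable iodide and a non-basic zinc nucleophile replace the triflate and the magnesium reagent. Treatment of 10 with I2, PPh3 and imidazole in CH2Cl2 at rt should give (S)-3-[2-(3,4-bis(benzyloxy)-5-methoxyphenyl)ethyl]-5-(iodomethyl)-4,5-dihydroisoxazole F3. Insertion of Zn dust into 12 in THF in the presence of LiCl should give [4-(benzyloxy)-3-methoxybenzyl]zinc chloride F4. Nickel-catalysed Negishi sp3–sp3 coupling of the two (Ni(acac)2 10 mol%, Bu4NI, 4-fluorostyrene, THF/NMP, −5 °C) should then give 15.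

Step 3. Iminium formation from the electron-rich enal may be slow, so that conversion stalls or the saturated aldehyde condenses with itself. Fallback, setting out from 3 and coming back at 4: over-reduction followed by re-oxidation. NaBH4 with NiCl2·6H2O (catalytic) in MeOH at 0 °C should reduce both the C=C bond and the aldehyde to give 3-[3,4-bis(benzyloxy)-5-methoxyphenyl]propan-1-ol F5. Dess–Martin oxidation (Dess–Martin periodinane, NaHCO3, CH2Cl2, rt) should then return aldehyde 4.

Further compounds
F1 | step 6 | racemic {3-[2-(3,4-bis(benzyloxy)-5-methoxyphenyl)ethyl]-4,5-dihydroisoxazol-5-yl}methanol | OCC1CC(CCc2cc(OC)c(OCc3ccccc3)c(OCc3ccccc3)c2)=NO1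
F2 | step 6 | (R)-{3-[2-(3,4-bis(benzyloxy)-5-methoxyphenyl)ethyl]-4,5-dihydroisoxazol-5-yl}methanol | OC[C@H]1CC(CCc2cc(OC)c(OCc3ccccc3)c(OCc3ccccc3)c2)=NO1
F3 | step 9 | (S)-3-[2-(3,4-bis(benzyloxy)-5-methoxyphenyl)ethyl]-5-(iodomethyl)-4,5-dihydroisoxazole | IC[C@@H]1CC(CCc2cc(OC)c(OCc3ccccc3)c(OCc3ccccc3)c2)=NO1
F4 | step 9 | [4-(benzyloxy)-3-methoxybenzyl]zinc chloride | COc1cc(C[Zn]Cl)ccc1OCc1ccccc1
F5 | step 3 | 3-[3,4-bis(benzyloxy)-5-methoxyphenyl]propan-1-ol | OCCCc1cc(OC)c(OCc2ccccc2)c(OCc2ccccc2)c1
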